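**Plan**

- Retrosynthetic cuts: O1–C2 of the dihydrobenzofuran (the last bond made); the two benzylic C–C bonds at the lactone (C3–CH2 by lactone enolate alkylation, C4–CH2 by Evans succinate alkylation); in each C6–C3 unit the C7–C8 bond (anti-aldol) and the aryl–C8 bond (arylacetic acid from a Pd arylation).
- Forward order: one aldol-derived diol 12 is divided into two benzylic bromides that differ only at O7 (silyl ether in 15, dimethylcarbamate in 25). Bromide 15 builds the β-benzyl lactone 20, bromide 25 alkylates it, and the oxygen ring is closed last, during the global desilylation.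
- Enabling feature: the 4-oxygenated guaiacyl ring on C2 makes C2 the methide carbon of a p-quinone methide once its phenol is freed. O1 is the phenol oxygen of ring A (the arene on the lactone C3 benzyl group), ortho to the carbon that carries C3, so O1 can add to C2 in a 5-exo-trig closure.
- Stereochemistry: C7''/C8'' of the open unit and C3 of the dihydrobenzofuran come from one MgCl2-catalysed anti-aldol on (4S)-4-benzyloxazolidinone. Lactone C4 comes from an Evans alkylation with the same auxiliary, lactone C3 from trans alkylation, and C2 from C3 in the ring closure.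

Key step: step 18

Remark: TBS = tert-butyldimethylsilyl (TBSO = its ether oxygen); the side chain on ring A is numbered C7–C9 (C7 and C8 become C2 and C3 of the dihydrobenzofuran) and that on ring B C7''–C9''; the MgCl2-catalysed aldol is assumed to follow the chelated-enolate sense of Evans alkylations (attack anti to the auxiliary benzyl group).

**Route**

Step 1
Reactants: 1 methyl 3-bromo-4-hydroxy-5-methoxybenzoate
Product: 2 methyl 3-bromo-5-methoxy-4-(TBSO)benzoate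
Conditions: TBSCl, imidazole, DMF, rt
Reagents that add atoms: tert-butyldimethylsilyl chloride, CC(C)(C)[Si](C)(C)Cl
Why: Standard silylation of an acidic phenol (imidazole-promoted silyl ether formation), which masks the phenol for the enolate chemistry that follows.

Step 2
Reactants: 2 aryl bromide; 3 (2-tert-butoxy-2-oxoethyl)zinc bromide
Product: 4 tert-butyl 2-[3-methoxy-5-(methoxycarbonyl)-2-(TBSO)phenyl]acetate
Conditions: Pd2(dba)3 (1 mol%), P(t-Bu)3 (2 mol%), THF, rt to 50 °C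
Reagents that add atoms: none
Why: Palladium-catalysed α-arylation of a zinc ester enolate (Reformatsky–Negishi coupling), which needs no strong base and should tolerate the methyl ester and the aryl silyl ether.

Step 3
Reactants: 4 tert-butyl arylacetate
Product: 5 2-[3-methoxy-5-(methoxycarbonyl)-2-(TBSO)phenyl]acetic acid
Conditions: CF3CO2H/CH2Cl2 (1:4), 0 °C to rt
Reagents that add atoms: none
Why: Acidolysis of the tert-butyl ester with loss of isobutene should leave the methyl benzoate and the electron-poor aryl silyl ether in place.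

Step 4
Reactants: 5 arylacetic acid; 6 (4S)-4-benzyl-1,3-oxazolidin-2-one
Product: 8 methyl 3-{2-[(4S)-4-benzyl-2-oxo-1,3-oxazolidin-3-yl]-2-oxoethyl}-5-methoxy-4-(TBSO)benzoate, via mixed pivalic anhydride 7 (not isolated)
Conditions: t-BuCOCl, Et3N, THF, −20 °C; then 6, LiCl, −20 °C to rt
Reagents that add atoms: none
Why: N-acylation of the oxazolidinone through the mixed pivalic anhydride (LiCl/Et3N protocol) is the standard entry to Evans imides.

Step 5
Reactants: 8 arylacetyl imide; 9 3-methoxy-4-(TBSO)benzaldehyde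
Product: 11 methyl 3-{(2R,3S)-1-[(4S)-4-benzyl-2-oxo-1,3-oxazolidin-3-yl]-3-hydroxy-3-[3-methoxy-4-(TBSO)phenyl]-1-oxopropan-2-yl}-5-methoxy-4-(TBSO)benzoate, via O-trimethylsilyl aldol adduct 10 (not isolated)
Conditions: MgCl2 (20 mol%), Et3N, Me3SiCl, EtOAc, rt; then 1 M HCl, THF, 0 °C
Reagents that add atoms: none
Why: Evans MgCl2-catalysed direct anti-aldol: soft enolisation gives the chelated Z-enolate, which should be attacked anti to the auxiliary benzyl group through a boat transition state, setting C8 and placing the carbinol C7 anti to it, while in situ silylation (10) suppresses retro-aldol.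

Step 6
Reactants: 11 aldol adduct
Product: 12 methyl 3-{(1S,2S)-1,3-dihydroxy-1-[3-methoxy-4-(TBSO)phenyl]propan-2-yl}-5-methoxy-4-(TBSO)benzoate
Conditions: NaBH4, THF/H2O (4:1), 0 °C to rt
Reagents that add atoms: none
Why: Reductive cleavage of the N-acyloxazolidinone: borohydride attacks only the activated imide carbonyl, so the aryl methyl ester should survive and the auxiliary is recovered.

Step 7
Reactants: 12 diol
Product: 13 methyl 3-{(1S,2S)-1,3-bis(TBSO)-1-[3-methoxy-4-(TBSO)phenyl]propan-2-yl}-5-methoxy-4-(TBSO)benzoate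
Conditions: TBSOTf, 2,6-lutidine, CH2Cl2, −78 to 0 °C
Reagents that add atoms: tert-butyldimethylsilyl trifluoromethanesulfonate, CC(C)(C)[Si](C)(C)OS(=O)(=O)C(F)(F)F
Why: Silylation with the silyl triflate and a hindered pyridine base should cap both the primary and the hindered benzylic hydroxyl.

Step 8
Reactants: 13 tetrasilylated ester
Product: 14 (3-{(1S,2S)-1,3-bis(TBSO)-1-[3-methoxy-4-(TBSO)phenyl]propan-2-yl}-5-methoxy-4-(TBSO)phenyl)methanol
Conditions: i-Bu2AlH, CH2Cl2, −78 °C; aq. potassium sodium tartrate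
Reagents that add atoms: none
Why: Low-temperature aluminium hydride reduction of the benzoate to the benzylic alcohol, to which silyl ethers are inert.

Step 9
Reactants: 14 benzylic alcohol
Product: 15 5-(bromomethyl)-1-{(1S,2S)-1,3-bis(TBSO)-1-[3-methoxy-4-(TBSO)phenyl]propan-2-yl}-3-methoxy-2-(TBSO)benzene
Conditions: CBr4, PPh3, 2,6-lutidine, CH2Cl2, 0 °C
Reagents that add atoms: carbon tetrabromide, BrC(Br)(Br)Br
Why: Appel bromination converts the primary benzylic alcohol into the bromide under neutral conditions that should spare the silyl ethers.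

Step 10
Reactants: 6 (4S)-4-benzyl-1,3-oxazolidin-2-one; 16 methyl 4-chloro-4-oxobutanoate
Product: 17 methyl 4-[(4S)-4-benzyl-2-oxo-1,3-oxazolidin-3-yl]-4-oxobutanoate
Conditions: n-BuLi, THF, −78 °C; then 16, −78 to 0 °C
Reagents that add atoms: none
Why: N-acylation of the lithiated oxazolidinone by the acid chloride, which is much faster than attack on the methyl ester.

Step 11
Reactants: 17 succinate imide; 15 benzylic bromide
Product: 18 methyl (3S)-4-[(4S)-4-benzyl-2-oxo-1,3-oxazolidin-3-yl]-3-[(3-{(1S,2S)-1,3-bis(TBSO)-1-[3-methoxy-4-(TBSO)phenyl]propan-2-yl}-5-methoxy-4-(TBSO)phenyl)methyl]-4-oxobutanoate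
Conditions: NaN(SiMe3)2, THF, −78 °C; then 15, −78 to −30 °C
Reagents that add atoms: none
Why: Evans asymmetric alkylation: the chelated sodium Z-enolate of the imide should be benzylated on the face anti to the auxiliary benzyl group, which sets the future lactone C4 as S.

Step 12
Reactants: 18 alkylated imide
Product: 20 (4S)-4-[(3-{(1S,2S)-1,3-bis(TBSO)-1-[3-methoxy-4-(TBSO)phenyl]propan-2-yl}-5-methoxy-4-(TBSO)phenyl)methyl]oxolan-2-one, via hydroxy ester 19 (not isolated)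
Conditions: NaBH4, THF/H2O (4:1), 0 °C to rt; then PPTS (cat.), CH2Cl2, rt
Reagents that add atoms: none
Why: Borohydride cleaves the imide to the primary alcohol 19, which should lactonise onto the methyl ester (acyl substitution forming the five-membered ring) without touching the stereocentre.

Step 13
Reactants: 12 diol
Product: 21 methyl 3-{(1S,2S)-1-hydroxy-1-[3-methoxy-4-(TBSO)phenyl]-3-(TBSO)propan-2-yl}-5-methoxy-4-(TBSO)benzoate
Conditions: TBSCl (1.1 equiv), imidazole, CH2Cl2, 0 °C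
Reagents that add atoms: tert-butyldimethylsilyl chloride, CC(C)(C)[Si](C)(C)Cl
Why: Chemoselective silylation: the primary hydroxyl should react far faster with TBSCl/imidazole than the hindered secondary benzylic one.

Step 14
Reactants: 21 secondary alcohol
Product: 23 methyl 3-{(1S,2S)-1-[(dimethylcarbamoyl)oxy]-1-[3-methoxy-4-(TBSO)phenyl]-3-(TBSO)propan-2-yl}-5-methoxy-4-(TBSO)benzoate, via imidazole-1-carboxylate 22 (not isolated)
Conditions: CDI, MeCN, 40 °C; then Me2NH (2 M in THF), rt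
Reagents that add atoms: 1,1'-carbonyldiimidazole, O=C(n1ccnc1)n1ccnc1; dimethylamine, CNC
Why: Carbamoylation through the acyl imidazole (CDI activation, then aminolysis) installs at C7 a leaving group that should survive hydride and enolate chemistry.

Step 15
Reactants: 23 carbamate ester
Product: 24 (1S,2S)-2-[5-(hydroxymethyl)-3-methoxy-2-(TBSO)phenyl]-1-[3-methoxy-4-(TBSO)phenyl]-3-(TBSO)propyl dimethylcarbamate
Conditions: i-Bu2AlH, CH2Cl2, −78 °C; aq. potassium sodium tartrate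
Reagents that add atoms: none
Why: Low-temperature aluminium hydride reduction of the benzoate; the tertiary carbamate is much less electrophilic and should be retained.

Step 16
Reactants: 24 benzylic alcohol
Product: 25 (1S,2S)-2-[5-(bromomethyl)-3-methoxy-2-(TBSO)phenyl]-1-[3-methoxy-4-(TBSO)phenyl]-3-(TBSO)propyl dimethylcarbamate
Conditions: CBr4, PPh3, 2,6-lutidine, CH2Cl2, 0 °C
Reagents that add atoms: carbon tetrabromide, BrC(Br)(Br)Br
Why: Appel bromination of the only free (primary benzylic) hydroxyl under neutral conditions, compatible with the carbamate and silyl ethers.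

Step 17
Reactants: 20 β-benzyl lactone; 25 benzylic bromide
Product: 26 (3S,4S)-3-({3-[(1S,2S)-1-[(dimethylcarbamoyl)oxy]-1-[3-methoxy-4-(TBSO)phenyl]-3-(TBSO)propan-2-yl]-5-methoxy-4-(TBSO)phenyl}methyl)-4-[(3-{(1S,2S)-1,3-bis(TBSO)-1-[3-methoxy-4-(TBSO)phenyl]propan-2-yl}-5-methoxy-4-(TBSO)phenyl)methyl]oxolan-2-one
Conditions: LiN(SiMe3)2, THF, −78 °C; then 25, DMPU, −78 to −40 °C
Reagents that add atoms: none
Why: Enolate alkylation of a β-substituted γ-butyrolactone: the bromide should approach anti to the C4 benzyl group, which sets C3 trans to C4 and gives the (3S,4S) lactone.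

Step 18
Reactants: 26 fully protected lactone
Product: 29 (3S,4S)-4-({3-[(1S,2S)-1,3-dihydroxy-1-(4-hydroxy-3-methoxyphenyl)propan-2-yl]-4-hydroxy-5-methoxyphenyl}methyl)-3-{[(2R,3S)-2-(4-hydroxy-3-methoxyphenyl)-3-(hydroxymethyl)-7-methoxy-2,3-dihydro-1-benzofuran-5-yl]methyl}oxolan-2-one, via p-quinone methide 27 (not isolated), via tris-silylated phenylcoumaran 28 (not isolated)
Conditions: Bu4NF (10 equiv), THF, 0 °C to rt; aq. NH4Cl work-up (pH 6–7)
Reagents that add atoms: none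
Why: Fluoride first cleaves the four aryl silyl ethers; the phenoxide of the guaiacyl ring on C7 then expels the dimethylcarbamate by 1,6-elimination to give p-quinone methide 27, the phenoxide oxygen of ring A adds to the methide carbon to form the O1–C2 bond (28), and the three alkyl silyl ethers are cleaved last to give 29. The closest known reaction types are the fluoride-triggered 1,6-elimination of 4-silyloxybenzyl esters and carbamates to p-quinone methides and the phenol-to-quinone-methide closure that gives phenylcoumarans in β-5 lignin model chemistry. The dihydrofuran ring closes in the 5-exo-trig mode on the exocyclic methide carbon. C2 is controlled by the existing C3 centre: allylic 1,3-strain should hold the C3–H bond in the plane of the quinone methide, the tethered oxygen can only reach the face on which ring A sits, and the aryl group should end up trans to the CH2O substituent, giving (2R,3S); a direct SN2 displacement of the carbamate by the ring A phenoxide would invert C7 and converge on the same isomer. The step needs site selectivity between the two benzylic C7 oxygens, and this is secured by the leaving-group pattern: only C7 of the unit on ring A carries a carbamate, whereas C7'' carries a silyl ether that is converted into the alcohol, a non-leaving group under these basic conditions.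

**Compound list**

1 | methyl 3-bromo-4-hydroxy-5-methoxybenzoate | COC(=O)c1cc(Br)c(O)c(OC)c1 | starting material
2 | methyl 3-bromo-5-methoxy-4-(TBSO)benzoate | COC(=O)c1cc(Br)c(O[Si](C)(C)C(C)(C)C)c(OC)c1 | intermediate
3 | (2-tert-butoxy-2-oxoethyl)zinc bromide | CC(C)(C)OC(=O)C[Zn]Br | starting material
4 | tert-butyl 2-[3-methoxy-5-(methoxycarbonyl)-2-(TBSO)phenyl]acetate | COC(=O)c1cc(CC(=O)OC(C)(C)C)c(O[Si](C)(C)C(C)(C)C)c(OC)c1 | intermediate
5 | 2-[3-methoxy-5-(methoxycarbonyl)-2-(TBSO)phenyl]acetic acid | COC(=O)c1cc(CC(=O)O)c(O[Si](C)(C)C(C)(C)C)c(OC)c1 | intermediate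
6 | (4S)-4-benzyl-1,3-oxazolidin-2-one | O=C1N[C@@H](Cc2ccccc2)CO1 | starting material
7 | mixed anhydride of 5 with pivalic acid | COC(=O)c1cc(CC(=O)OC(=O)C(C)(C)C)c(O[Si](C)(C)C(C)(C)C)c(OC)c1 | intermediate
8 | methyl 3-{2-[(4S)-4-benzyl-2-oxo-1,3-oxazolidin-3-yl]-2-oxoethyl}-5-methoxy-4-(TBSO)benzoate | COC(=O)c1cc(CC(=O)N2[C@@H](Cc3ccccc3)COC2=O)c(O[Si](C)(C)C(C)(C)C)c(OC)c1 | intermediate
9 | 3-methoxy-4-(TBSO)benzaldehyde | COc1cc(C=O)ccc1O[Si](C)(C)C(C)(C)C | starting material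
10 | O-trimethylsilyl ether of aldol adduct 11 | COc1cc([C@@H](O[Si](C)(C)C)[C@H](C(=O)N2[C@@H](Cc3ccccc3)COC2=O)c2cc(C(=O)OC)cc(OC)c2O[Si](C)(C)C(C)(C)C)ccc1O[Si](C)(C)C(C)(C)C | intermediate
11 | methyl 3-{(2R,3S)-1-[(4S)-4-benzyl-2-oxo-1,3-oxazolidin-3-yl]-3-hydroxy-3-[3-methoxy-4-(TBSO)phenyl]-1-oxopropan-2-yl}-5-methoxy-4-(TBSO)benzoate | COc1cc([C@@H](O)[C@H](C(=O)N2[C@@H](Cc3ccccc3)COC2=O)c2cc(C(=O)OC)cc(OC)c2O[Si](C)(C)C(C)(C)C)ccc1O[Si](C)(C)C(C)(C)C | intermediate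
12 | methyl 3-{(1S,2S)-1,3-dihydroxy-1-[3-methoxy-4-(TBSO)phenyl]propan-2-yl}-5-methoxy-4-(TBSO)benzoate | COc1cc([C@@H](O)[C@H](CO)c2cc(C(=O)OC)cc(OC)c2O[Si](C)(C)C(C)(C)C)ccc1O[Si](C)(C)C(C)(C)C | intermediate
13 | methyl 3-{(1S,2S)-1,3-bis(TBSO)-1-[3-methoxy-4-(TBSO)phenyl]propan-2-yl}-5-methoxy-4-(TBSO)benzoate | COc1cc([C@@H](O[Si](C)(C)C(C)(C)C)[C@H](CO[Si](C)(C)C(C)(C)C)c2cc(C(=O)OC)cc(OC)c2O[Si](C)(C)C(C)(C)C)ccc1O[Si](C)(C)C(C)(C)C | intermediate
14 | (3-{(1S,2S)-1,3-bis(TBSO)-1-[3-methoxy-4-(TBSO)phenyl]propan-2-yl}-5-methoxy-4-(TBSO)phenyl)methanol | COc1cc([C@@H](O[Si](C)(C)C(C)(C)C)[C@H](CO[Si](C)(C)C(C)(C)C)c2cc(CO)cc(OC)c2O[Si](C)(C)C(C)(C)C)ccc1O[Si](C)(C)C(C)(C)C | intermediate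
15 | 5-(bromomethyl)-1-{(1S,2S)-1,3-bis(TBSO)-1-[3-methoxy-4-(TBSO)phenyl]propan-2-yl}-3-methoxy-2-(TBSO)benzene | COc1cc([C@@H](O[Si](C)(C)C(C)(C)C)[C@H](CO[Si](C)(C)C(C)(C)C)c2cc(CBr)cc(OC)c2O[Si](C)(C)C(C)(C)C)ccc1O[Si](C)(C)C(C)(C)C | intermediate
16 | methyl 4-chloro-4-oxobutanoate | COC(=O)CCC(Cl)=O | starting material
17 | methyl 4-[(4S)-4-benzyl-2-oxo-1,3-oxazolidin-3-yl]-4-oxobutanoate | COC(=O)CCC(=O)N1[C@@H](Cc2ccccc2)COC1=O | intermediate
18 | methyl (3S)-4-[(4S)-4-benzyl-2-oxo-1,3-oxazolidin-3-yl]-3-[(3-{(1S,2S)-1,3-bis(TBSO)-1-[3-methoxy-4-(TBSO)phenyl]propan-2-yl}-5-methoxy-4-(TBSO)phenyl)methyl]-4-oxobutanoate | COc1cc([C@@H](O[Si](C)(C)C(C)(C)C)[C@H](CO[Si](C)(C)C(C)(C)C)c2cc(C[C@@H](CC(=O)OC)C(=O)N3[C@@H](Cc4ccccc4)COC3=O)cc(OC)c2O[Si](C)(C)C(C)(C)C)ccc1O[Si](C)(C)C(C)(C)C | intermediate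
19 | methyl (3S)-3-[(3-{(1S,2S)-1,3-bis(TBSO)-1-[3-methoxy-4-(TBSO)phenyl]propan-2-yl}-5-methoxy-4-(TBSO)phenyl)methyl]-4-hydroxybutanoate | COc1cc([C@@H](O[Si](C)(C)C(C)(C)C)[C@H](CO[Si](C)(C)C(C)(C)C)c2cc(C[C@@H](CC(=O)OC)CO)cc(OC)c2O[Si](C)(C)C(C)(C)C)ccc1O[Si](C)(C)C(C)(C)C | intermediate
20 | (4S)-4-[(3-{(1S,2S)-1,3-bis(TBSO)-1-[3-methoxy-4-(TBSO)phenyl]propan-2-yl}-5-methoxy-4-(TBSO)phenyl)methyl]oxolan-2-one | COc1cc([C@@H](O[Si](C)(C)C(C)(C)C)[C@H](CO[Si](C)(C)C(C)(C)C)c2cc(C[C@@H]3COC(=O)C3)cc(OC)c2O[Si](C)(C)C(C)(C)C)ccc1O[Si](C)(C)C(C)(C)C | intermediate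
21 | methyl 3-{(1S,2S)-1-hydroxy-1-[3-methoxy-4-(TBSO)phenyl]-3-(TBSO)propan-2-yl}-5-methoxy-4-(TBSO)benzoate | COc1cc([C@@H](O)[C@H](CO[Si](C)(C)C(C)(C)C)c2cc(C(=O)OC)cc(OC)c2O[Si](C)(C)C(C)(C)C)ccc1O[Si](C)(C)C(C)(C)C | intermediate
22 | methyl 3-{(1S,2S)-1-[(1H-imidazole-1-carbonyl)oxy]-1-[3-methoxy-4-(TBSO)phenyl]-3-(TBSO)propan-2-yl}-5-methoxy-4-(TBSO)benzoate | COc1cc([C@@H](OC(=O)n2ccnc2)[C@H](CO[Si](C)(C)C(C)(C)C)c2cc(C(=O)OC)cc(OC)c2O[Si](C)(C)C(C)(C)C)ccc1O[Si](C)(C)C(C)(C)C | intermediate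
23 | methyl 3-{(1S,2S)-1-[(dimethylcarbamoyl)oxy]-1-[3-methoxy-4-(TBSO)phenyl]-3-(TBSO)propan-2-yl}-5-methoxy-4-(TBSO)benzoate | COc1cc([C@@H](OC(=O)N(C)C)[C@H](CO[Si](C)(C)C(C)(C)C)c2cc(C(=O)OC)cc(OC)c2O[Si](C)(C)C(C)(C)C)ccc1O[Si](C)(C)C(C)(C)C | intermediate
24 | (1S,2S)-2-[5-(hydroxymethyl)-3-methoxy-2-(TBSO)phenyl]-1-[3-methoxy-4-(TBSO)phenyl]-3-(TBSO)propyl dimethylcarbamate | COc1cc([C@@H](OC(=O)N(C)C)[C@H](CO[Si](C)(C)C(C)(C)C)c2cc(CO)cc(OC)c2O[Si](C)(C)C(C)(C)C)ccc1O[Si](C)(C)C(C)(C)C | intermediate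
25 | (1S,2S)-2-[5-(bromomethyl)-3-methoxy-2-(TBSO)phenyl]-1-[3-methoxy-4-(TBSO)phenyl]-3-(TBSO)propyl dimethylcarbamate | COc1cc([C@@H](OC(=O)N(C)C)[C@H](CO[Si](C)(C)C(C)(C)C)c2cc(CBr)cc(OC)c2O[Si](C)(C)C(C)(C)C)ccc1O[Si](C)(C)C(C)(C)C | intermediate
26 | (3S,4S)-3-({3-[(1S,2S)-1-[(dimethylcarbamoyl)oxy]-1-[3-methoxy-4-(TBSO)phenyl]-3-(TBSO)propan-2-yl]-5-methoxy-4-(TBSO)phenyl}methyl)-4-[(3-{(1S,2S)-1,3-bis(TBSO)-1-[3-methoxy-4-(TBSO)phenyl]propan-2-yl}-5-methoxy-4-(TBSO)phenyl)methyl]oxolan-2-one | COc1cc([C@@H](O[Si](C)(C)C(C)(C)C)[C@H](CO[Si](C)(C)C(C)(C)C)c2cc(C[C@@H]3COC(=O)[C@H]3Cc3cc(OC)c(O[Si](C)(C)C(C)(C)C)c(c3)[C@@H](CO[Si](C)(C)C(C)(C)C)[C@H](OC(=O)N(C)C)c3ccc(O[Si](C)(C)C(C)(C)C)c(OC)c3)cc(OC)c2O[Si](C)(C)C(C)(C)C)ccc1O[Si](C)(C)C(C)(C)C | intermediate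
27 | p-quinone methide from 26: aryl silyl ethers cleaved, carbamate expelled, C7 doubly bonded to a 3-methoxy-4-oxocyclohexa-2,5-dien-1-ylidene ring, (S) at C8 | COc1cc([C@@H](O[Si](C)(C)C(C)(C)C)[C@H](CO[Si](C)(C)C(C)(C)C)c2cc(C[C@@H]3COC(=O)[C@H]3Cc3cc(OC)c(O)c(c3)[C@@H](CO[Si](C)(C)C(C)(C)C)C=C3C=CC(=O)C(OC)=C3)cc(OC)c2O)ccc1O | intermediate
28 | tris-O-TBS ether of 29 (TBS on O7'', O9'' and on the hydroxymethyl oxygen of the dihydrobenzofuran) | COc1cc([C@@H](O[Si](C)(C)C(C)(C)C)[C@H](CO[Si](C)(C)C(C)(C)C)c2cc(C[C@@H]3COC(=O)[C@H]3Cc3cc(OC)c4c(c3)[C@@H](CO[Si](C)(C)C(C)(C)C)[C@H](c3ccc(O)c(OC)c3)O4)cc(OC)c2O)ccc1O | intermediate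
29 | (3S,4S)-4-({3-[(1S,2S)-1,3-dihydroxy-1-(4-hydroxy-3-methoxyphenyl)propan-2-yl]-4-hydroxy-5-methoxyphenyl}methyl)-3-{[(2R,3S)-2-(4-hydroxy-3-methoxyphenyl)-3-(hydroxymethyl)-7-methoxy-2,3-dihydro-1-benzofuran-5-yl]methyl}oxolan-2-one | COc1cc([C@@H](O)[C@H](CO)c2cc(C[C@@H]3COC(=O)[C@H]3Cc3cc(OC)c4c(c3)[C@@H](CO)[C@H](c3ccc(O)c(OC)c3)O4)cc(OC)c2O)ccc1O | target

**Step count and risks**

Total steps: 18. Longest linear sequence: 13 steps (steps 1–9, 11, 12, 17, 18).

Steps most likely to fail: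

1. Step 18. The quinone methide may be captured intermolecularly by water or fluoride before the ring A phenoxide is free, or slow loss of silanolate at C7'' may open a second ring closure on the open unit; either would erode site selectivity. The fallback sets out from 12 and comes back to the route at 29, and closes the ring before the fragments are joined by the acid-catalysed phenylcoumaran closure known from β-5 lignin models. Bu4NF/AcOH should remove the two aryl silyl ethers of 12 to give methyl 3-[(1S,2S)-1,3-dihydroxy-1-(4-hydroxy-3-methoxyphenyl)propan-2-yl]-4-hydroxy-5-methoxybenzoate F1. Catalytic TsOH in dioxane should ionise the 4-hydroxybenzylic alcohol and close it, trans under thermodynamic control, to methyl (2R,3S)-2-(4-hydroxy-3-methoxyphenyl)-3-(hydroxymethyl)-7-methoxy-2,3-dihydro-1-benzofuran-5-carboxylate F2. TBSCl/imidazole should give the bis-silyl ether methyl (2R,3S)-7-methoxy-2-[3-methoxy-4-(TBSO)phenyl]-3-[(TBSO)methyl]-2,3-dihydro-1-benzofuran-5-carboxylate F3. i-Bu2AlH should then give the benzylic alcohol {(2R,3S)-7-methoxy-2-[3-methoxy-4-(TBSO)phenyl]-3-[(TBSO)methyl]-2,3-dihydro-1-benzofuran-5-yl}methanol F4, and CBr4/PPh3 the bromide (2R,3S)-5-(bromomethyl)-7-methoxy-2-[3-methoxy-4-(TBSO)phenyl]-3-[(TBSO)methyl]-2,3-dihydro-1-benzofuran F5. Alkylation of the lithium enolate of 20 with F5 should give the hexasilylated trans-lactone F6, from which Bu4NF only has to remove six silyl groups to deliver 29.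

2. Step 5. Anti/syn selectivity may be poor, or the acidic α-aryl centre may epimerise under the amine base during the long reaction. The fallback sets out from 8 and 9 and comes back at 11. The preformed dibutylboron enolate of 8 (Bu2BOTf, i-Pr2NEt, CH2Cl2, −78 °C) is treated with 9 precomplexed with Et2AlCl (Heathcock anti-aldol). The reaction then runs through an open transition state at low temperature with no free amine base at room temperature, and the boron-chelated enolate should again be attacked anti to the auxiliary benzyl group. This fallback makes no compound outside the list (F0).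

3. Step 17. The electron-rich 4-silyloxybenzyl bromide may ionise or self-alkylate, or proton transfer may outrun C-alkylation of the hindered partners. The fallback sets out from 24 and 20 and comes back at 26, replacing the alkylation by an aldol addition and radical deoxygenation. MnO2 should oxidise 24 to (1S,2S)-2-[5-formyl-3-methoxy-2-(TBSO)phenyl]-1-[3-methoxy-4-(TBSO)phenyl]-3-(TBSO)propyl dimethylcarbamate F7. Addition of the lithium enolate of 20 (LiN(SiMe3)2, THF, −78 °C) to F7 should give, trans at the lactone, the β-hydroxy lactone F8 (the analogue of 26 with a hydroxyl on the ring A benzylic carbon, as a mixture of carbinol epimers). 1,1'-Thiocarbonyldiimidazole should convert it into the O-(imidazole-1-carbothioyl) derivative F9, and Bu3SnH/AIBN in toluene at 80 °C (Barton–McCombie deoxygenation) should remove the benzylic oxygen to give 26.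

**Further compounds**

F1 | step 18 | methyl 3-[(1S,2S)-1,3-dihydroxy-1-(4-hydroxy-3-methoxyphenyl)propan-2-yl]-4-hydroxy-5-methoxybenzoate | COc1cc([C@@H](O)[C@H](CO)c2cc(C(=O)OC)cc(OC)c2O)ccc1O
F2 | step 18 | methyl (2R,3S)-2-(4-hydroxy-3-methoxyphenyl)-3-(hydroxymethyl)-7-methoxy-2,3-dihydro-1-benzofuran-5-carboxylate | COC(=O)c1cc(OC)c2c(c1)[C@@H](CO)[C@H](c1ccc(O)c(OC)c1)O2
F3 | step 18 | methyl (2R,3S)-7-methoxy-2-[3-methoxy-4-(TBSO)phenyl]-3-[(TBSO)methyl]-2,3-dihydro-1-benzofuran-5-carboxylate | COC(=O)c1cc(OC)c2c(c1)[C@@H](CO[Si](C)(C)C(C)(C)C)[C@H](c1ccc(O[Si](C)(C)C(C)(C)C)c(OC)c1)O2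
F4 | step 18 | {(2R,3S)-7-methoxy-2-[3-methoxy-4-(TBSO)phenyl]-3-[(TBSO)methyl]-2,3-dihydro-1-benzofuran-5-yl}methanol | OCc1cc(OC)c2c(c1)[C@@H](CO[Si](C)(C)C(C)(C)C)[C@H](c1ccc(O[Si](C)(C)C(C)(C)C)c(OC)c1)O2
F5 | step 18 | (2R,3S)-5-(bromomethyl)-7-methoxy-2-[3-methoxy-4-(TBSO)phenyl]-3-[(TBSO)methyl]-2,3-dihydro-1-benzofuran | BrCc1cc(OC)c2c(c1)[C@@H](CO[Si](C)(C)C(C)(C)C)[C@H](c1ccc(O[Si](C)(C)C(C)(C)C)c(OC)c1)O2
F6 | step 18 | hexa-O-TBS ether of 29 (all three phenols, O7'', O9'' and the hydroxymethyl oxygen of the dihydrobenzofuran silylated) | COc1cc([C@@H](O[Si](C)(C)C(C)(C)C)[C@H](CO[Si](C)(C)C(C)(C)C)c2cc(C[C@@H]3COC(=O)[C@H]3Cc3cc(OC)c4c(c3)[C@@H](CO[Si](C)(C)C(C)(C)C)[C@H](c3ccc(O[Si](C)(C)C(C)(C)C)c(OC)c3)O4)cc(OC)c2O[Si](C)(C)C(C)(C)C)ccc1O[Si](C)(C)C(C)(C)C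
F0 | step 5 | none | none
F7 | step 17 | (1S,2S)-2-[5-formyl-3-methoxy-2-(TBSO)phenyl]-1-[3-methoxy-4-(TBSO)phenyl]-3-(TBSO)propyl dimethylcarbamate | COc1cc([C@@H](OC(=O)N(C)C)[C@H](CO[Si](C)(C)C(C)(C)C)c2cc(C=O)cc(OC)c2O[Si](C)(C)C(C)(C)C)ccc1O[Si](C)(C)C(C)(C)C
F8 | step 17 | analogue of 26 with a hydroxyl on the ring A benzylic carbon attached to lactone C3 (carbinol epimers) | COc1cc([C@@H](O[Si](C)(C)C(C)(C)C)[C@H](CO[Si](C)(C)C(C)(C)C)c2cc(C[C@@H]3COC(=O)[C@H]3C(O)c3cc(OC)c(O[Si](C)(C)C(C)(C)C)c(c3)[C@@H](CO[Si](C)(C)C(C)(C)C)[C@H](OC(=O)N(C)C)c3ccc(O[Si](C)(C)C(C)(C)C)c(OC)c3)cc(OC)c2O[Si](C)(C)C(C)(C)C)ccc1O[Si](C)(C)C(C)(C)C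
F9 | step 17 | O-(1H-imidazole-1-carbothioyl) derivative of F8 | COc1cc([C@@H](O[Si](C)(C)C(C)(C)C)[C@H](CO[Si](C)(C)C(C)(C)C)c2cc(C[C@@H]3COC(=O)[C@H]3C(OC(=S)n3ccnc3)c3cc(OC)c(O[Si](C)(C)C(C)(C)C)c(c3)[C@@H](CO[Si](C)(C)C(C)(C)C)[C@H](OC(=O)N(C)C)c3ccc(O[Si](C)(C)C(C)(C)C)c(OC)c3)cc(OC)c2O[Si](C)(C)C(C)(C)C)ccc1O[Si](C)(C)C(C)(C)C
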